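## Structural features

The target is a flavan: an aromatic ring A fused to a saturated pyran ring (O1, C2, C3, C4, C4a, C8a), with the aryl ring B attached at C2. C2 is the only stereocentre; it is benzylic, oxygen-bearing and S-configured (O1 > C1' > C3 > H), and it has no neighbouring stereocentre or functional group that could relay asymmetry. Ring A has the phloroglucinol pattern (O1, 5-OH, 7-OH) with a 3-methylbut-2-enyl group at C8, between O1 and the C7 hydroxyl, and an unsubstituted, strongly nucleophilic C6. Ring B carries its hydroxyl (C3') and methoxyl (C5') both meta to C1', so neither can stabilise a cation at C2, and neither can activate a vinyl group at C1' by conjugation. The fragile elements are the trisubstituted prenyl alkene (no hydrogenation, and acid can add the C7 hydroxyl across it) and the electron-rich polyphenol (oxidation under base, electrophilic attack at C6). The real difficulties are the isolated stereocentre and the placement of the prenyl group at C8 and not at C6. The key step uses the fact that the pyran ring is the formal (4+2) adduct of a ring A ortho-quinone methide (O1=C8a–C4a=C4) and the vinyl group (C2=C3) of a ring B styrene, so that C3–C4, O1–C2 and the C2 configuration arise in one event.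

## Logic of the disconnections

**15 back to 13.** The two acetal O–CH2 bonds on O5 and O7 and the carbamoyl O–C(=O) bond on O3' are re-formed in the retrosynthetic sense. Ring A needs ether-type masking so that it stays electron-rich enough to ionise at C4, and ring B must not be a free phenol in the key step. Nothing is gained in skeleton, but all protecting-group removal falls into one final operation that passes through 14. The forward step has to spare the prenyl alkene next to the C7 hydroxyl and the C2 ether: base first for the carbamate, then dilute acid for the acetals.

**13 back to 8 and 11 (through 12).** C3–C4 and O1–C2 are cut. Both lie in the pyran ring, their cleavage separates ring A from ring B, and the only stereocentre sits on one of them. A chiral bicycle becomes two achiral monocyclic arenes of similar size. The forward step must generate 12 from 8 under an acid mild enough for the acetals and the prenyl group, hold both partners on one chiral catalyst, and add across the vinyl group faster than 12 alkylates aromatic carbons. For the last reason ring B enters as 11 and not as 10: a free phenol meta to the vinyl group would direct attack to its own ortho carbons, whereas the N–H carbamate still offers a hydrogen-bond donor without activating the ring.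

**11 back to 10.** The O3'–C(=O) bond is cut. The carbamate arises by an addition that has no by-product. It must be installed after the olefination because it would not survive a basic ylide.

**10 back to 9.** The vinyl C=C bond is cut, and the terminal carbon is traced to a Wittig methylenation of the formyl group. This reduces ring B to a commercial aldehyde. The olefination must tolerate a free phenol, which is met by an excess of the ylide.

**8 back to 7.** The C4–H bond is cut (reduction of the formyl group). The aldehyde is the stable oxidation level for all earlier steps, and its hydrogen bond to the neighbouring hydroxyl is what differentiates the three phenols. The reduction must be cold and the product must be handled at neutral pH, because 8 ionises easily.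

**7 back to 5 (through 6).** The C8–CH2 bond of the prenyl group is cut and traced to an O–C bond by a [3,3] shift. Direct C-alkylation of a phloroglucinol ring has no positional control, whereas a sigmatropic shift delivers the group only to the carbon ortho to the oxygen it leaves, and the other ortho carbon is blocked by the formyl group. The positional problem becomes an O-alkylation problem. The ether must be the tertiary 1,1-dimethylallyl ether, and the shift must outrun loss of the allyl group.

**5 back to 4 and 2.** The O–C(tertiary) bond is cut. A tertiary allyl ether cannot be made by SN2, but palladium-catalysed allylic substitution delivers oxygen to the more substituted allyl terminus. The forward step needs kinetic control (low temperature, short time) so that the branched ether does not isomerise to the linear one.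

**4 back to 3.** Two acetal O–CH2 bonds are cut. The chelated hydroxyl of 3 is the least reactive, so two equivalents of alkylating agent should stop at 4. The step asks only for stoichiometric control.

**2 back to 1.** The carbonate O–C(=O) bond is cut. 2 is the activated form of the tertiary alcohol 1. The acylation must avoid ionisation of the tertiary allylic system, which prior deprotonation secures.

## Other disconnections considered

Alternative 1: Ring A is cut at C4a–C8a and C5–C6.

- **Forward step.** Cyclobutenone A2 (future C6, C7, C8, C8a, with the prenyl group on the future C8) is heated with siloxyalkyne A3 (future C4a and C5 plus the C4–C3–C2 chain with the R carbinol already in place). The cascade is 4π opening to a vinylketene, (2+2) addition to the ynol silyl ether, a second 4π opening, 6π closure and tautomerisation, and would give phenol A1. Removal of the triethylsilyl group, Mitsunobu closure of O1–C2 with inversion (R carbinol to 2S) and desilylation would follow.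
- **In its favour.** Every ring A substituent is placed by the pericyclic sequence, so there is no C6/C8 ambiguity and no Claisen step; on regiocontrol of ring A this plan is the better one. The stereocentre would come from an established asymmetric ketone reduction and be transferred by an established SN2 closure; on reliability of stereocontrol it is also the better one, because the chosen plan relies on an enantioselection without precedent.
- **Against it.** A2 and A3 are each several steps from commercial material and both are sensitive (a 3-siloxycyclobutenone with an allylic substituent, a siloxyalkyne carrying a silyl-protected benzylic carbinol). Ene or (2+2) reactions of the ketene intermediates with the prenyl alkene cannot be excluded. Four silyl ethers of two kinds must be differentiated.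
- **Comparison.** The mechanism is thermal, catalyst-free and predictable; the chosen plan is catalyst-dependent. In structure, this plan builds ring A and leaves the pyran ring and its closure to later steps, so it forms fewer target bonds per step. In step economy it would probably need well over a dozen steps against nine, and is clearly the poorer.

Alternative 2: Ring A is cut at C5–C6.

- **Forward step.** Dihydropyran A5 already holds O1, C2 (S), C3, C4, C4a and C8a, with an ester on C4a and a CH(prenyl)C(=O)CH3 chain on C8a. A strong base such as LiN(SiMe3)2 would form the methyl ketone enolate (C6), which acylates at the ester carbon (C5) across the C4a=C8a bond in a Dieckmann-type six-membered closure. Loss of methoxide and tautomerisation of the cyclohexenedione would give resorcinol A4.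
- **In its favour.** The stereocentre exists before ring A and is not acidic, so it is not at risk. The prenyl group sits on the only carbon between the ketone and C8a; on prenyl regiochemistry this plan is the equal of the chosen one. A4 has the 5,7-hydroxyls free and needs only fluoride to reach the target; on the endgame it is the better plan, because no acid meets the prenyl phenol. The ring-forming reaction belongs to a well-known class (polyketide-type aromatisation), which is better precedent than the chosen key step has.
- **Against it.** The most acidic hydrogen of A5 is at C8, so the wanted C6 enolate needs a dianion. The ester is a deactivated vinylogous carbonate. Liberated methoxide could open the pyran by exchange at C8a before aromatisation. Above all, an enantioselective synthesis of A5 is a long project of its own.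
- **Comparison.** The mechanism is ionic and driven by aromatisation, and is more secure than the chosen key step. In structure, it shifts all the difficulty into a densely functionalised precursor. In step economy it is clearly the poorer.

Alternative 3: The pyran ring is cut at C4–C4a and O1–C2, the same C–O bond as in the chosen plan but a different C–C bond.

- **Forward step.** N-aryloxyacetamide A7 and 3-arylcyclopropene A8 would be joined by a rhodium catalyst carrying a chiral cyclopentadienyl ligand (a CpRh(C2H4)2-type precatalyst, oxidised in the flask to trivalent rhodium). The O–NHAc group directs metalation of C4a–H, the strained alkene inserts, β-carbon elimination opens the three-membered ring, and O–N cleavage delivers O1 to the aryl-bearing carbon to give 2H-chromene A6. Selective reduction of C3=C4 and acetal cleavage would follow.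
- **In its favour.** It is as convergent as the chosen plan: two arenes are joined, the pyran is closed and C2 is set in one step (equal). The racemic annulation type is established for simple N-aryloxyamides with cyclopropenes, so ring construction has the better precedent. C4a–H is the only ortho hydrogen of A7, so site selectivity is not in question (equal). No quinone methide is involved, so alkylation at C6 of ring A is not an issue (better).
- **Against it.** The established cases use 3,3-disubstituted cyclopropenes. A8 has a hydrogen at C3, is prone to ene dimerisation, and would give a tertiary stereocentre whose control by the catalyst is as unproven as in the chosen plan (equal uncertainty). A7 requires O-amination of a hindered, oxidation-prone phenol. The prenyl alkene next to the directing group can bind rhodium. A6 needs a chemoselective reduction beside the prenyl alkene, and 2-aryl-2H-chromenes can lose configuration by reversible oxa-6π ring opening.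
- **Comparison.** The mechanism is organometallic and redox-neutral with a more plausible ring-forming step, but its enantiocontrol is no better founded. In structure it reaches the wrong oxidation level at C3–C4. In step economy it would be about one to two steps longer.

Key step: step 8

**Assumption:** the sense of induction of the phosphoric acid cannot be derived from precedent. Whichever catalyst antipode favours 2S would be used.

**Remark on the design:** ring B enters the cycloaddition as the N-phenylcarbamate 11, made from phenol 10, for the reason set out under the second disconnection; the free 3'-phenol 14 is released in the last step. TRIP is 3,3'-bis(2,4,6-triisopropylphenyl)-1,1'-binaphthyl-2,2'-diyl hydrogen phosphate.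

## Route

Step 1
Reactants: 1 2-methylbut-3-en-2-ol
Product: 2 methyl 2-methylbut-3-en-2-yl carbonate
Conditions: n-BuLi (1.05 equiv), THF, −78 °C; ClCO2Me, −78 °C → rt
Reagents that add atoms: methyl chloroformate, COC(=O)Cl
Why: O-acylation of a lithium alkoxide; prior deprotonation makes the hindered tertiary allylic alcohol react cleanly and avoids ionisation of the allylic system.

Step 2
Reactants: 3 2,4,6-trihydroxybenzaldehyde
Product: 4 2-hydroxy-4,6-bis(methoxymethoxy)benzaldehyde
Conditions: MOMCl (2.1 equiv), i-Pr2NEt (2.5 equiv), CH2Cl2, 0 °C → rt
Reagents that add atoms: chloromethyl methyl ether, COCCl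
Why: Williamson-type acetal formation; once one ortho hydroxyl is alkylated the other stays locked in a hydrogen bond to the formyl oxygen and is the least nucleophilic, so two equivalents should stop at the 4,6-bis-acetal.

Step 3
Reactants: 4 2-hydroxy-4,6-bis(methoxymethoxy)benzaldehyde; 2 methyl 2-methylbut-3-en-2-yl carbonate (1.5 equiv)
Product: 5 2-[(2-methylbut-3-en-2-yl)oxy]-4,6-bis(methoxymethoxy)benzaldehyde
Conditions: Pd(PPh3)4 (3 mol %), THF, 0 °C → rt, stopped at full conversion
Reagents that add atoms: none
Why: Tsuji–Trost O-allylation: zerovalent palladium ionises the carbonate, CO2 is lost, the methoxide deprotonates the phenol, and the phenoxide attacks the 1,1-dimethylallyl palladium cation at its more substituted end under kinetic control; low temperature and short time prevent re-ionisation to the linear ether.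

Step 4
Reactants: 5 2-[(2-methylbut-3-en-2-yl)oxy]-4,6-bis(methoxymethoxy)benzaldehyde
Product: 7 2-hydroxy-4,6-bis(methoxymethoxy)-3-(3-methylbut-2-enyl)benzaldehyde, via cyclohexadienone 6 (not isolated)
Conditions: PhNEt2, 150 °C
Reagents that add atoms: none
Why: Aromatic Claisen rearrangement ([3,3]); only one ortho carbon carries hydrogen, so dienone 6 enolises irreversibly and the inverted allyl unit, now a 3-methylbut-2-enyl group, ends up on the carbon that becomes C8; the gem-dimethyl group accelerates the shift and the amine solvent buffers traces of acid.

Step 5
Reactants: 7 2-hydroxy-4,6-bis(methoxymethoxy)-3-(3-methylbut-2-enyl)benzaldehyde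
Product: 8 2-(hydroxymethyl)-3,5-bis(methoxymethoxy)-6-(3-methylbut-2-enyl)phenol
Conditions: NaBH4 (1.0 equiv), MeOH/THF, 0 °C; pH 7 buffer; used at once without acidic silica
Reagents that add atoms: none
Why: Borohydride reduction of an aryl aldehyde, which leaves acetals and the alkene untouched; low temperature and neutral work-up avoid premature ionisation of the electron-rich benzylic alcohol and over-reduction through the quinone methide.

Step 6
Reactants: 9 3-hydroxy-5-methoxybenzaldehyde
Product: 10 3-ethenyl-5-methoxyphenol
Conditions: Ph3PCH3Br (2.5 equiv), KOt-Bu (2.5 equiv), THF, 0 °C → rt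
Reagents that add atoms: methyltriphenylphosphonium bromide, C[P+](c1ccccc1)(c1ccccc1)c1ccccc1.[Br-]
Why: Wittig methylenation; the first equivalent of ylide is spent deprotonating the phenol, and the phenoxide is meta to the formyl group and does not deactivate it by conjugation, so the second equivalent olefinates.

Step 7
Reactants: 10 3-ethenyl-5-methoxyphenol
Product: 11 (3-ethenyl-5-methoxyphenyl) N-phenylcarbamate
Conditions: PhNCO (1.1 equiv), Et3N (5 mol %), CH2Cl2, rt
Reagents that add atoms: phenyl isocyanate, O=C=Nc1ccccc1
Why: Base-catalysed addition of a phenol to an isocyanate (carbamoylation), with no by-product; it turns the ring-activating hydroxyl into a weakly donating acyloxy group that still carries an N–H hydrogen-bond donor.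

Step 8
Reactants: 8 2-(hydroxymethyl)-3,5-bis(methoxymethoxy)-6-(3-methylbut-2-enyl)phenol; 11 (3-ethenyl-5-methoxyphenyl) N-phenylcarbamate (3 equiv, excess recoverable)
Product: 13 [3-[(2S)-5,7-bis(methoxymethoxy)-8-(3-methylbut-2-enyl)chroman-2-yl]-5-methoxyphenyl] N-phenylcarbamate, via ortho-quinone methide 12 (not isolated)
Conditions: TRIP (10 mol %; one antipode, chosen for the (2S) product), 5 Å MS, PhMe, 25 °C; 8 added over 8 h by syringe pump
Reagents that add atoms: none
Why: Proposed new method: the phosphoric acid protonates the benzylic hydroxyl of 8, water leaves with the push of the C8a hydroxyl and the ortho and para acetal oxygens, and quinone methide 12 stays hydrogen-bonded through its carbonyl oxygen to the P–OH group while the phosphoryl oxygen holds the carbamate N–H of 11; the closest known reaction types are the phosphoric acid-catalysed inverse-demand hetero-Diels–Alder reactions of ortho-quinone methides with ortho-hydroxystyrenes and with N–H enecarbamates, and the racemic thermal cycloaddition with plain styrenes, none of which covers a styrene whose only handle is a meta carbamate. The terminal CH2 of the styrene bonds to C4 and the carbonyl oxygen collapses onto the developing benzylic cation at C2, so the pyran ring closes in one asynchronous (4+2) cycloaddition (in the stepwise limit, conjugate addition followed by six-membered ion-pair collapse), forming C3–C4 and O1–C2. Regiochemistry follows from polarity: the nucleophilic terminal carbon of the styrene meets the electrophilic methide carbon, and the aryl-stabilised carbon is the only site for oxygen. C2 is the only new stereocentre, and its configuration is decided by which face of the styrene is presented to C4 once both partners are anchored to the same phosphate inside the pocket of the two 2,4,6-triisopropylphenyl groups; the methide carbon is unsubstituted, so no diastereoselectivity arises. The step needs cycloaddition at the vinyl group in preference to alkylation of aromatic carbons, to oligomerisation through C6 of ring A and to reaction at the prenyl alkene. This is secured by the carbamate (ring B is no longer a phenol, so hydrogen-bond-assisted ortho-alkylation is shut off), by the acetal and not phenolic oxygens of ring A, by the weak acid, by the excess of 11 and by the slow addition of 8. The prenyl alkene cannot span O1 and C4 and is more hindered than the styrene, and the acetals should tolerate the catalyst at room temperature. Because 12 does not form without acid at this temperature, each cycloaddition should take place on the chiral catalyst.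

Step 9
Reactants: 13 [3-[(2S)-5,7-bis(methoxymethoxy)-8-(3-methylbut-2-enyl)chroman-2-yl]-5-methoxyphenyl] N-phenylcarbamate
Product: 15 (2S)-2-(3-hydroxy-5-methoxyphenyl)-8-(3-methylbut-2-enyl)chromane-5,7-diol, via free 3'-phenol 14 (not isolated)
Conditions: K2CO3 (1.5 equiv), degassed MeOH, rt; then HCl added to ca. 1 M, 25 → 40 °C
Reagents that add atoms: none
Why: E1cB methanolysis of the N–H aryl carbamate (through phenyl isocyanate, trapped by the solvent) followed by acid-catalysed transacetalisation of the two methoxymethyl ethers; C2 should not epimerise because the meta-oxygenated ring B cannot stabilise a cation there, and dilute acid at or below 40 °C keeps the C7 hydroxyl from adding to the prenyl alkene.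

## Compound list

1 | 2-methylbut-3-en-2-ol | CC(C)(O)C=C | starting material
2 | methyl 2-methylbut-3-en-2-yl carbonate | COC(=O)OC(C)(C)C=C | intermediate
3 | 2,4,6-trihydroxybenzaldehyde | O=Cc1c(O)cc(O)cc1O | starting material
4 | 2-hydroxy-4,6-bis(methoxymethoxy)benzaldehyde | COCOc1cc(O)c(C=O)c(OCOC)c1 | intermediate
5 | 2-[(2-methylbut-3-en-2-yl)oxy]-4,6-bis(methoxymethoxy)benzaldehyde | C=CC(C)(C)Oc1cc(OCOC)cc(OCOC)c1C=O | intermediate
6 | 2,4-bis(methoxymethoxy)-5-(3-methylbut-2-enyl)-6-oxocyclohexa-1,3-diene-1-carbaldehyde (not isolated) | O=CC1=C(OCOC)C=C(OCOC)C(CC=C(C)C)C1=O | intermediate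
7 | 2-hydroxy-4,6-bis(methoxymethoxy)-3-(3-methylbut-2-enyl)benzaldehyde | COCOc1cc(OCOC)c(CC=C(C)C)c(O)c1C=O | intermediate
8 | 2-(hydroxymethyl)-3,5-bis(methoxymethoxy)-6-(3-methylbut-2-enyl)phenol | OCc1c(OCOC)cc(OCOC)c(CC=C(C)C)c1O | intermediate
9 | 3-hydroxy-5-methoxybenzaldehyde | COc1cc(O)cc(C=O)c1 | starting material
10 | 3-ethenyl-5-methoxyphenol | COc1cc(O)cc(C=C)c1 | intermediate
11 | (3-ethenyl-5-methoxyphenyl) N-phenylcarbamate | COc1cc(OC(=O)Nc2ccccc2)cc(C=C)c1 | intermediate
12 | 3,5-bis(methoxymethoxy)-6-methylidene-2-(3-methylbut-2-enyl)cyclohexa-2,4-dien-1-one (not isolated) | C=C1C(OCOC)=CC(OCOC)=C(CC=C(C)C)C1=O | intermediate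
13 | [3-[(2S)-5,7-bis(methoxymethoxy)-8-(3-methylbut-2-enyl)chroman-2-yl]-5-methoxyphenyl] N-phenylcarbamate | COc1cc(OC(=O)Nc2ccccc2)cc([C@@H]2CCc3c(OCOC)cc(OCOC)c(CC=C(C)C)c3O2)c1 | intermediate
14 | 3-[(2S)-5,7-bis(methoxymethoxy)-8-(3-methylbut-2-enyl)chroman-2-yl]-5-methoxyphenol (not isolated) | COc1cc(O)cc([C@@H]2CCc3c(OCOC)cc(OCOC)c(CC=C(C)C)c3O2)c1 | intermediate
15 | (2S)-2-(3-hydroxy-5-methoxyphenyl)-8-(3-methylbut-2-enyl)chromane-5,7-diol | COc1cc(O)cc([C@@H]2CCc3c(O)cc(O)c(CC=C(C)C)c3O2)c1 | target

## Step count and least certain steps

Total step count: 9. Longest linear sequence: 6 steps (3 → 4 → 5 → 7 → 8 → 13 → 15; steps 2, 3, 4, 5, 8, 9).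

**Step 8 (key step, proposed new method).** Three processes are most likely to go wrong.
- Poor facial selectivity, because the carbamate N–H is several atoms away from the reacting alkene and may not fix the styrene in the pocket.
- Diversion of the quinone methide into alkylation at C6 of ring A units of 8 or of the product, which would lead to oligomers.
- Slow cycloaddition, because the styrene has only meta substituents and is a weak 2π partner.

Fallback, by known chemistry only, leaving the route at 7 and rejoining it at 15: commercial 1-(3-hydroxy-5-methoxyphenyl)ethanone F1 would be protected with MOMCl and i-Pr2NEt as 1-[3-methoxy-5-(methoxymethoxy)phenyl]ethanone F2. Claisen–Schmidt condensation of F2 with 7 (KOH, EtOH, rt) should give (E)-3-[2-hydroxy-4,6-bis(methoxymethoxy)-3-(3-methylbut-2-enyl)phenyl]-1-[3-methoxy-5-(methoxymethoxy)phenyl]prop-2-en-1-one F3. Asymmetric transfer hydrogenation with RuCl(p-cymene)[(R,R)-TsDPEN] and HCO2Na in H2O/MeOH reduces first the enone alkene and then the ketone, leaves the prenyl alkene alone, and should give 2-[(3R)-3-hydroxy-3-[3-methoxy-5-(methoxymethoxy)phenyl]propyl]-3,5-bis(methoxymethoxy)-6-(3-methylbut-2-enyl)phenol F4. Mitsunobu closure (PPh3, DIAD, THF, 0 °C) with inversion at the carbinol carbon should give (2S)-5,7-bis(methoxymethoxy)-2-[3-methoxy-5-(methoxymethoxy)phenyl]-8-(3-methylbut-2-enyl)chromane F5. The acid stage of step 9 would then release 15.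

**Step 3.** The risk is attack at the less substituted allyl end, or later palladium-mediated isomerisation of the tertiary ether to the linear prenyl ether, made worse by the low nucleophilicity of the chelated phenoxide. Fallback from 4, rejoining at 5: copper-catalysed O-alkylation with 2-chloro-2-methylbut-3-yne (CuCl2 cat., DBU, MeCN, 0 °C) to 2-[(2-methylbut-3-yn-2-yl)oxy]-4,6-bis(methoxymethoxy)benzaldehyde F6, then semi-hydrogenation (H2, Pd/CaCO3 poisoned with Pb(OAc)2, quinoline) to 5.

**Step 4.** The risk is loss of the tertiary allyl group as isoprene at the temperature of the shift, which would return 4, or an ipso shift to the formyl-bearing carbon followed by a second shift to the carbon between the two acetals. Fallback from 3, rejoining at 7: direct C-alkylation with 1-bromo-3-methylbut-2-ene and DBU in THF to 2,4,6-trihydroxy-3-(3-methylbut-2-enyl)benzaldehyde F7 (the two open ring carbons of 3 are equivalent), then MOMCl (2 equiv) and i-Pr2NEt, which should leave free the hydroxyl flanked by the formyl and prenyl groups and so give 7. The position of the free hydroxyl would have to be confirmed before going on.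

**Step 9.** The risk is acid-promoted addition of the C7 hydroxyl, or of the solvent, to the prenyl alkene during acetal cleavage. Fallback from 14 (isolated after the K2CO3 stage), rejoining at 15: non-protic exchange of the acetals with TMSOTf and 2,2'-bipyridyl in CH2Cl2 at 0 °C should give (2S)-2-[3-methoxy-5-(trimethylsilyloxy)phenyl]-8-(3-methylbut-2-enyl)-5,7-bis(trimethylsilyloxy)chromane F8, which water hydrolyses to 15 without a strong Brønsted acid.

## Further compounds

F1 | step 8 | 1-(3-hydroxy-5-methoxyphenyl)ethanone | CC(=O)c1cc(O)cc(OC)c1
F2 | step 8 | 1-[3-methoxy-5-(methoxymethoxy)phenyl]ethanone | CC(=O)c1cc(OC)cc(OCOC)c1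
F3 | step 8 | (E)-3-[2-hydroxy-4,6-bis(methoxymethoxy)-3-(3-methylbut-2-enyl)phenyl]-1-[3-methoxy-5-(methoxymethoxy)phenyl]prop-2-en-1-one | COCOc1cc(OC)cc(C(=O)/C=C/c2c(OCOC)cc(OCOC)c(CC=C(C)C)c2O)c1
F4 | step 8 | 2-[(3R)-3-hydroxy-3-[3-methoxy-5-(methoxymethoxy)phenyl]propyl]-3,5-bis(methoxymethoxy)-6-(3-methylbut-2-enyl)phenol | COCOc1cc(OC)cc([C@H](O)CCc2c(OCOC)cc(OCOC)c(CC=C(C)C)c2O)c1
F5 | step 8 | (2S)-5,7-bis(methoxymethoxy)-2-[3-methoxy-5-(methoxymethoxy)phenyl]-8-(3-methylbut-2-enyl)chromane | COCOc1cc(OC)cc([C@@H]2CCc3c(OCOC)cc(OCOC)c(CC=C(C)C)c3O2)c1
F6 | step 3 | 2-[(2-methylbut-3-yn-2-yl)oxy]-4,6-bis(methoxymethoxy)benzaldehyde | C#CC(C)(C)Oc1cc(OCOC)cc(OCOC)c1C=O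
F7 | step 4 | 2,4,6-trihydroxy-3-(3-methylbut-2-enyl)benzaldehyde | O=Cc1c(O)cc(O)c(CC=C(C)C)c1O
F8 | step 9 | (2S)-2-[3-methoxy-5-(trimethylsilyloxy)phenyl]-8-(3-methylbut-2-enyl)-5,7-bis(trimethylsilyloxy)chromane | COc1cc(O[Si](C)(C)C)cc([C@@H]2CCc3c(O[Si](C)(C)C)cc(O[Si](C)(C)C)c(CC=C(C)C)c3O2)c1
A1 | alternative 1 | 2-[(3R)-3-[3-methoxy-5-(triisopropylsilyloxy)phenyl]-3-(triethylsilyloxy)propyl]-6-(3-methylbut-2-enyl)-3,5-bis(triisopropylsilyloxy)phenol | COc1cc(O[Si](C(C)C)(C(C)C)C(C)C)cc([C@H](O[Si](CC)(CC)CC)CCc2c(O[Si](C(C)C)(C(C)C)C(C)C)cc(O[Si](C(C)C)(C(C)C)C(C)C)c(CC=C(C)C)c2O)c1
A2 | alternative 1 | 4-(3-methylbut-2-enyl)-3-(triisopropylsilyloxy)cyclobut-2-en-1-one | CC(C)=CCC1C(=O)C=C1O[Si](C(C)C)(C(C)C)C(C)C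
A3 | alternative 1 | triethyl-[(1R)-1-[3-methoxy-5-(triisopropylsilyloxy)phenyl]-5-(triisopropylsilyloxy)pent-4-ynoxy]silane | COc1cc(O[Si](C(C)C)(C(C)C)C(C)C)cc([C@H](O[Si](CC)(CC)CC)CCC#CO[Si](C(C)C)(C(C)C)C(C)C)c1
A4 | alternative 2 | (2S)-2-[3-methoxy-5-(triisopropylsilyloxy)phenyl]-8-(3-methylbut-2-enyl)chromane-5,7-diol | COc1cc(O[Si](C(C)C)(C(C)C)C(C)C)cc([C@@H]2CCc3c(O)cc(O)c(CC=C(C)C)c3O2)c1
A5 | alternative 2 | methyl (2S)-2-[3-methoxy-5-(triisopropylsilyloxy)phenyl]-6-(6-methyl-2-oxohept-5-en-3-yl)-3,4-dihydro-2H-pyran-5-carboxylate | COc1cc(O[Si](C(C)C)(C(C)C)C(C)C)cc([C@@H]2CCC(C(=O)OC)=C(C(CC=C(C)C)C(C)=O)O2)c1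
A6 | alternative 3 | (2S)-5,7-bis(methoxymethoxy)-2-[3-methoxy-5-(methoxymethoxy)phenyl]-8-(3-methylbut-2-enyl)-2H-chromene | COc1cc(OCOC)cc([C@@H]2C=Cc3c(OCOC)cc(OCOC)c(CC=C(C)C)c3O2)c1
A7 | alternative 3 | N-[3,5-bis(methoxymethoxy)-2-(3-methylbut-2-enyl)phenoxy]acetamide | CC(=O)NOc1cc(OCOC)cc(OCOC)c1CC=C(C)C
A8 | alternative 3 | 1-(cycloprop-2-en-1-yl)-3-methoxy-5-(methoxymethoxy)benzene | COCOc1cc(OC)cc(C2C=C2)c1
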